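Plan

- Retrosynthesis: the last operation is an epimerisation at C5. Before it, the cyclohexenone ring is cut at C7=C7a and at C3a–C4, giving an α-allyl γ-butyrolactone (C7a = lactone carbonyl, C3a = its α-carbon, O1 = lactone oxygen) and 3-methoxybut-3-en-2-one (C4–C7). The lactone is cut at C3a–allyl and C3–aryl back to (S)-5-methylfuran-2(5H)-one.
- Enabling feature: O1–C7a=C7–C6=O in the six-membered ring is a vinylogous ester, the enol ether of a cyclohexane-1,3-dione formed with the oxygen of the five-membered ring. C7a can therefore be a carboxyl-level carbon and the C2 alkoxide a leaving group that returns.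
- Forward: butenolide, then trans-aryl lactone, then allyl lactone. A one-pot Michael/Claisen/cyclodehydration annulation then builds the carbocycle, the quaternary C3a and the vinylogous ester, while the five-membered ring opens and recloses.
- Stereochemistry: C2 from (S)-but-3-yn-2-ol; C3 by conjugate addition anti to the C2 methyl; C3a by Michael addition anti to the C3 aryl; C5 by equilibration to the pseudoequatorial methoxy epimer.

Key step: step 6

Remark (assumption): locants C2–C7a follow the 1-benzofuran numbering of the target; 3,4,5-trimethoxyphenylmagnesium bromide is taken as the commercial THF solution.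

Route

Step 1
Reactants: 1 (S)-but-3-yn-2-ol
Product: 2 (S)-4-hydroxypent-2-ynoic acid
Conditions: n-BuLi (2.1 equiv), THF, −78 °C; CO2, −78 °C → rt; aq. HCl
Reagents that add atoms: carbon dioxide, O=C=O
Why: Carboxylation of the alkoxide–acetylide dianion is a standard route to 4-hydroxy-2-alkynoic acids and does not touch the carbinol stereocenter, which becomes C2 of the target.

Step 2
Reactants: 2 (S)-4-hydroxypent-2-ynoic acid
Product: 4 (S)-5-methylfuran-2(5H)-one, via (S,Z)-4-hydroxypent-2-enoic acid 3 (not isolated)
Conditions: H2 (1 atm), Pd/BaSO4 (5 % Pd), quinoline, MeOH, rt; then TsOH (cat.), CH2Cl2, rt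
Reagents that add atoms: none
Why: cis-Selective semihydrogenation of the alkyne over poisoned palladium should give the Z-hydroxy acid, which lactonises to the butenolide without affecting the stereocenter.

Step 3
Reactants: 4 (S)-5-methylfuran-2(5H)-one; 5 3,4,5-trimethoxyphenylmagnesium bromide
Product: 6 (4S,5S)-5-methyl-4-(3,4,5-trimethoxyphenyl)oxolan-2-one
Conditions: 5 (1.3 equiv), CuBr·SMe2 (10 mol %), THF, −40 °C; then 1 M aq. HCl
Reagents that add atoms: none
Why: Copper-catalysed conjugate addition of the aryl Grignard reagent to the butenolide should deliver the aryl group to the β-carbon on the face anti to the adjacent methyl group, setting the aryl-bearing center trans to methyl by substrate control.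

Step 4
Reactants: 6 (4S,5S)-5-methyl-4-(3,4,5-trimethoxyphenyl)oxolan-2-one
Product: 7 (3R,4S,5S)-5-methyl-3-(prop-2-en-1-yl)-4-(3,4,5-trimethoxyphenyl)oxolan-2-one
Conditions: LiN(i-Pr)2 (1.05 equiv), THF, −78 °C; allyl bromide (1.2 equiv), −78 → −30 °C
Reagents that add atoms: allyl bromide, C=CCBr
Why: Alkylation of the lithium lactone enolate should occur anti to the neighbouring aryl group (enolate alkylation), and the configuration of this carbon is immaterial because it is planarised again in step 6.

Step 5
Reactants: 8 3,3-dimethoxybutan-2-one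
Product: 9 3-methoxybut-3-en-2-one
Conditions: KHSO4 (cat.), hydroquinone (trace), neat, 140 °C, MeOH distilled off; then distillation at reduced pressure
Reagents that add atoms: none
Why: Acid-catalysed loss of methanol from the α-keto ketal (ketal to enol ether elimination) should give the 2-methoxy enone, driven by removal of methanol.

Step 6
Reactants: 7 (3R,4S,5S)-5-methyl-3-(prop-2-en-1-yl)-4-(3,4,5-trimethoxyphenyl)oxolan-2-one; 9 3-methoxybut-3-en-2-one
Product: 12 (2S,3R,3aR)-5-methoxy-2-methyl-3a-(prop-2-en-1-yl)-3-(3,4,5-trimethoxyphenyl)-3,3a,4,5-tetrahydro-1-benzofuran-6(2H)-one (both C5 epimers), via keto lactone 10 (not isolated), via hydroxy dione 11 (not isolated)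
Conditions: LiN(i-Pr)2 (1.1 equiv), THF/DMPU, −78 °C; 9 (1.3 equiv), −78 → −40 °C; KOt-Bu (1.0 equiv) in t-BuOH/THF, −40 °C → rt; then 2 M aq. HCl, THF, rt → 40 °C
Reagents that add atoms: none
Why: Proposed new method: the enolate of 7 adds through its α-carbon (C3a) to the terminal carbon (C4) of enone 9, alkoxide-mediated proton transfer moves the resulting enolate to the methyl group (C7), and this enolate attacks the lactone carbonyl (C7a) in a Claisen condensation whose leaving group is the tethered C2 alkoxide, so that the stabilised 1,3-diketonate of 11 forms irreversibly; acid then lets the C2 hydroxyl add back to C7a and the hemiketal lose water to give the vinylogous ester. The closest known reaction types are the Michael–Claisen annulation of ester enolates with enones to cyclohexane-1,3-diones (the dimedone synthesis) and the Robinson annulation, but a non-stabilised lactone enolate as donor with the lactone itself as acyl acceptor has not been shown in one operation. The carbocycle closes 6-exo-trig (enolate carbon on the lactone C=O) and the five-membered ring recloses 5-exo-trig by hemiketalisation followed by dehydration. C3a is set by approach of the enone to the enolate face anti to the vicinal C3 aryl group, which places allyl cis and the new C3a–C4 bond trans to aryl as in the target; C5 arises without control and is settled in step 7. The step needs 1,4- over 1,2-addition and closure through the C7 and not the C5 enolate: the hindered tetrasubstituted enolate, whose 1,2-adducts revert under the alkoxide stage, should secure the first, and ring size secures the second, since the C5 enolate could only form a cyclobutanone whereas the C7 enolate forms a six-membered ring and is then drained as the diketonate.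

Step 7
Reactants: 12 (2S,3R,3aR)-5-methoxy-2-methyl-3a-(prop-2-en-1-yl)-3-(3,4,5-trimethoxyphenyl)-3,3a,4,5-tetrahydro-1-benzofuran-6(2H)-one (both C5 epimers)
Product: 13 (2S,3R,3aR,5R)-5-methoxy-2-methyl-3a-(prop-2-en-1-yl)-3-(3,4,5-trimethoxyphenyl)-3,3a,4,5-tetrahydro-1-benzofuran-6(2H)-one
Conditions: KOt-Bu (0.2 equiv), t-BuOH/THF, 0 °C → rt; pH 7 buffer
Reagents that add atoms: none
Why: Reversible α'-enolisation of the α-methoxy ketone (base-mediated epimerisation under thermodynamic control) should converge on the epimer with the methoxy group pseudoequatorial and trans to the pseudoaxial allyl group on C3a, which avoids the 1,3-diaxial contact of the other epimer, while C3a bears no hydrogen and C2 and C3 are not acidic.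

Compound list

1 | (S)-but-3-yn-2-ol | C[C@H](O)C#C | starting material
2 | (S)-4-hydroxypent-2-ynoic acid | C[C@H](O)C#CC(=O)O | intermediate
3 | (S,Z)-4-hydroxypent-2-enoic acid | C[C@H](O)/C=C\C(=O)O | intermediate
4 | (S)-5-methylfuran-2(5H)-one | C[C@@H]1OC(=O)C=C1 | intermediate
5 | 3,4,5-trimethoxyphenylmagnesium bromide | COc1cc([Mg]Br)cc(OC)c1OC | starting material
6 | (4S,5S)-5-methyl-4-(3,4,5-trimethoxyphenyl)oxolan-2-one | C[C@@H]1OC(=O)C[C@H]1c1cc(OC)c(OC)c(OC)c1 | intermediate
7 | (3R,4S,5S)-5-methyl-3-(prop-2-en-1-yl)-4-(3,4,5-trimethoxyphenyl)oxolan-2-one | C=CC[C@H]1C(=O)O[C@@H](C)[C@@H]1c1cc(OC)c(OC)c(OC)c1 | intermediate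
8 | 3,3-dimethoxybutan-2-one | CC(=O)C(C)(OC)OC | starting material
9 | 3-methoxybut-3-en-2-one | CC(=O)C(=C)OC | intermediate
10 | (3R,4R,5S)-3-(2-methoxy-3-oxobutyl)-5-methyl-3-(prop-2-en-1-yl)-4-(3,4,5-trimethoxyphenyl)oxolan-2-one (side-chain epimers) | C=CC[C@]1(CC(OC)C(C)=O)C(=O)O[C@@H](C)[C@@H]1c1cc(OC)c(OC)c(OC)c1 | intermediate
11 | (4R)-4-[(1R,2S)-2-hydroxy-1-(3,4,5-trimethoxyphenyl)propyl]-6-methoxy-4-(prop-2-en-1-yl)cyclohexane-1,3-dione (C6 epimers) | C=CC[C@@]1(CC(OC)C(=O)CC1=O)[C@H]([C@H](C)O)c1cc(OC)c(OC)c(OC)c1 | intermediate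
12 | (2S,3R,3aR)-5-methoxy-2-methyl-3a-(prop-2-en-1-yl)-3-(3,4,5-trimethoxyphenyl)-3,3a,4,5-tetrahydro-1-benzofuran-6(2H)-one (both C5 epimers) | C=CC[C@]12CC(OC)C(=O)C=C1O[C@@H](C)[C@@H]2c1cc(OC)c(OC)c(OC)c1 | intermediate
13 | (2S,3R,3aR,5R)-5-methoxy-2-methyl-3a-(prop-2-en-1-yl)-3-(3,4,5-trimethoxyphenyl)-3,3a,4,5-tetrahydro-1-benzofuran-6(2H)-one | C=CC[C@]12C[C@@H](OC)C(=O)C=C1O[C@@H](C)[C@@H]2c1cc(OC)c(OC)c(OC)c1 | target

Count and risks

Total steps: 7. Longest linear sequence: 6 steps (steps 1, 2, 3, 4, 6, 7); step 5 is a one-step branch.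

The three steps most likely to fail:

1. Step 6 (the step that bears the label for a proposed new method). What may go wrong: 1,2-addition or anionic oligomerisation of the enone in competition with the Michael addition, retro-Michael loss of the quaternary center on warming, insufficient facial selectivity at C3a, or sluggish Claisen closure at the hindered lactone carbonyl. Fallback: it sets out from 7 and comes back to the route at 12, and it runs the annulation stepwise by known reactions. Compound 7 is O-silylated (LiN(i-Pr)2, then TBSCl, THF/DMPU, −78 °C) to the silyl ketene acetal tert-butyldimethyl{[(4R,5S)-5-methyl-3-(prop-2-en-1-yl)-4-(3,4,5-trimethoxyphenyl)-4,5-dihydrofuran-2-yl]oxy}silane F1 as the nucleophile. Mukaiyama–Michael addition of this acetal to 9 (TBSOTf cat., CH2Cl2, −78 °C) should give, again by attack anti to the aryl group, the silyl enol ether (3R,4R,5S)-3-[3-(tert-butyldimethylsilyloxy)-2-methoxybut-2-en-1-yl]-5-methyl-3-(prop-2-en-1-yl)-4-(3,4,5-trimethoxyphenyl)oxolan-2-one F2 as a mixture of double-bond isomers. Mild acid hydrolysis (aq. HCl, THF) releases keto lactone 10, now isolated. Claisen cyclisation of 10 (KOt-Bu, t-BuOH/THF, rt) gives 11, and TsOH (cat.) in toluene closes it to 12.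

2. Step 7. What may go wrong: an unfavourable or slowly established epimer equilibrium at C5, or base-induced opening of the vinylogous ester. Fallback: it sets out from 7 and comes back to the route at 13; C5 is then set kinetically by substrate control instead of by equilibration. Compound 7 is annulated under the conditions of step 6 (or stepwise as in the fallback for step 6) with but-3-en-2-one in place of 9. This runs through (3S,4R,5S)-5-methyl-3-(3-oxobutyl)-3-(prop-2-en-1-yl)-4-(3,4,5-trimethoxyphenyl)oxolan-2-one F3 and then (4S)-4-[(1R,2S)-2-hydroxy-1-(3,4,5-trimethoxyphenyl)propyl]-4-(prop-2-en-1-yl)cyclohexane-1,3-dione F4 , neither isolated, to the methoxy-free enone (2S,3R,3aS)-2-methyl-3a-(prop-2-en-1-yl)-3-(3,4,5-trimethoxyphenyl)-3,3a,4,5-tetrahydro-1-benzofuran-6(2H)-one F5 , which is isolated. Its kinetic α'-enolate (LiN(i-Pr)2, THF, −78 °C) is hydroxylated with 2-(phenylsulfonyl)-3-phenyloxaziridine from the face anti to the pseudoaxial allyl group to give (2S,3R,3aR,5R)-5-hydroxy-2-methyl-3a-(prop-2-en-1-yl)-3-(3,4,5-trimethoxyphenyl)-3,3a,4,5-tetrahydro-1-benzofuran-6(2H)-one F6 as the trans alcohol. O-Methylation (MeI, Ag2O, CH2Cl2, rt) then gives 13.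

3. Step 3. What may go wrong: γ-deprotonation of the butenolide by the Grignard reagent, with loss of material and of enantiopurity through the achiral 2-oxidofuran, or insufficient anti selectivity. Fallback: it sets out from 4 and comes back to the route at 6 by rhodium-catalysed 1,4-addition of 3,4,5-trimethoxyphenylboronic acid ([Rh(cod)OH]2 cat., dioxane/H2O, 60 °C) under near-neutral conditions. The aryl group is delivered by carbometalation anti to the methyl group and no strong base is present. This fallback makes no compound outside the compound list, which the line F0 records.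

Further compounds

F1 | step 6 | tert-butyldimethyl{[(4R,5S)-5-methyl-3-(prop-2-en-1-yl)-4-(3,4,5-trimethoxyphenyl)-4,5-dihydrofuran-2-yl]oxy}silane | C=CCC1=C(O[Si](C)(C)C(C)(C)C)O[C@@H](C)[C@@H]1c1cc(OC)c(OC)c(OC)c1
F2 | step 6 | (3R,4R,5S)-3-[3-(tert-butyldimethylsilyloxy)-2-methoxybut-2-en-1-yl]-5-methyl-3-(prop-2-en-1-yl)-4-(3,4,5-trimethoxyphenyl)oxolan-2-one | C=CC[C@]1(CC(OC)=C(C)O[Si](C)(C)C(C)(C)C)C(=O)O[C@@H](C)[C@@H]1c1cc(OC)c(OC)c(OC)c1
F3 | step 7 | (3S,4R,5S)-5-methyl-3-(3-oxobutyl)-3-(prop-2-en-1-yl)-4-(3,4,5-trimethoxyphenyl)oxolan-2-one | C=CC[C@]1(CCC(C)=O)C(=O)O[C@@H](C)[C@@H]1c1cc(OC)c(OC)c(OC)c1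
F4 | step 7 | (4S)-4-[(1R,2S)-2-hydroxy-1-(3,4,5-trimethoxyphenyl)propyl]-4-(prop-2-en-1-yl)cyclohexane-1,3-dione | C=CC[C@@]1(CCC(=O)CC1=O)[C@H]([C@H](C)O)c1cc(OC)c(OC)c(OC)c1
F5 | step 7 | (2S,3R,3aS)-2-methyl-3a-(prop-2-en-1-yl)-3-(3,4,5-trimethoxyphenyl)-3,3a,4,5-tetrahydro-1-benzofuran-6(2H)-one | C=CC[C@]12CCC(=O)C=C1O[C@@H](C)[C@@H]2c1cc(OC)c(OC)c(OC)c1
F6 | step 7 | (2S,3R,3aR,5R)-5-hydroxy-2-methyl-3a-(prop-2-en-1-yl)-3-(3,4,5-trimethoxyphenyl)-3,3a,4,5-tetrahydro-1-benzofuran-6(2H)-one | C=CC[C@]12C[C@@H](O)C(=O)C=C1O[C@@H](C)[C@@H]2c1cc(OC)c(OC)c(OC)c1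
F0 | step 3 | none | none
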